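**Numbering and assumptions.** Lignan locants are used throughout: C7–C8(C9)–C8'(C9')–C7' is the butane core, ring A sits on C7, ring B on C7', and ring C on C7'' of the C7''–C8''(C9'') side chain that hangs from O-4' of ring B. Compounds are numbered in the order of their first appearance in the steps.

Remark on the chemistry: the sense of induction of the BINOL phosphate in step 4 cannot be predicted. The route is written for whichever antipode of 3,3'-bis(2,4,6-triisopropylphenyl)-1,1'-binaphthyl-2,2'-diyl hydrogen phosphate (TRIP) arylates the methyl group on the (R)-configured carbon of 4.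

Remark on the chemistry: 4-iodo-2-methoxyphenol (9) is taken as a commercial compound.

## Analysis of the target

The target 23 is an open-chain sesquineolignan whose core is a 2,3-dimethylbutane, C7–C8(C9)–C8'(C9')–C7', with the guaiacyl ring A on C7 and the 3',5'-dimethoxy-4'-oxy ring B on C7'. The 4'-oxygen of ring B is bound to C8'' of a 1-arylpropan-1-ol that carries the second guaiacyl ring, ring C, on C7''. There are four stereocentres in two pairs: C8 (S) and C8' (R) are erythro, the arrangement that would be meso if rings A and B were alike, and C8'' (S) and C7'' (S) form a threo aryl ether alcohol. Ring B separates the two pairs, so neither can steer the other and each must be set on its own in the absolute sense. The sensitive groups are the two free phenols, the C7'' benzylic alcohol para to an oxygen (it ionises under acid and can be hydrogenolysed), and C8'', which is enolisable in any carbonyl precursor. The main difficulty is that the core has no functional group at all, so C8 and C8' must be set with the help of groups that later disappear. The strategy rests on the position of C7 and C7': each sits one bond beyond the carbon that carries C9 or C9', so once C9 and C9' are drawn at the carboxamide level the two benzylic carbons turn into the mirror-image methyl groups of a meso diamide of 2,3-dimethylsuccinic acid. Arylating one of them fixes C8 and C8' together.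

## Retrosynthetic reasoning

**23 ⇒ 22 (O–benzyl bonds on rings A and C).** The two phenols of 23 are carried as benzyl ethers and released together at the end. Cutting here keeps free phenols away from every organometallic, hydride and Mitsunobu step. The forward hydrogenolysis must leave the C7'' benzylic alcohol intact.

**22 ⇒ 21 ⇒ 19 + 20, and 19 ⇒ 18 ⇒ 16 + 17 (C7''–H, C1''–C7'' and O-4'–C8'').** The ether oxygen is the only link between the core and the side chain, so the side chain is cut off there. C8'' comes from the chiral pool: the ring B phenol of 16 displaces the hydroxyl of methyl (R)-lactate 17 with inversion. Ring C is then attached as the aryl nucleophile 20 to the amide 19, and C7'' is set last by 1,2-induction in the reduction of ketone 21. In this order the labile benzylic alcohol is exposed to only one further step.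

**16 ⇒ 15 ⇒ 14 ⇒ 13 ⇒ 12 ⇒ 11 (oxidation level of C9 and C9').** The two methyl groups of 15 are traced back to the two carboxamide carbons of 11 through the bis-sulfonate 14, the diol 13 and the acyl-activated diamide 12. Nothing is cut, but the disconnection that follows becomes possible: the amides turn the otherwise inert C7 and C7' into addressable positions. Both ends are treated in the same flask at each stage. Ring B carries a methoxymethyl ether and ring A a benzyl ether, so that only the ring B phenol is released in 16.

**11 ⇒ 8 + 10 (C1–C7).** The ring A benzyl group is removed as the aryl iodide 10, leaving the free methyl group of 8. The forward reaction is a directed methyl C–H arylation under achiral conditions, because the methyl group left in 8 is the one a chiral catalyst would disfavour.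

**8 ⇒ 4 + 7 (C1'–C7', the key disconnection).** Removing ring B as iodide 7 gives the meso diamide 4. This cut creates a mirror plane, so the whole stereochemical problem of the core reduces to choosing between two enantiotopic methyl groups. The erythro relationship is already present in the starting acid. The forward reaction must select one amide–methyl pair and stop after one arylation. Ring B goes first because 7 is made in two steps from the cheap phenol 5 and can be spent in the exploratory step.

**4 ⇒ 1 + 2 via 3; 7 ⇒ 6 ⇒ 5; 10 ⇒ 9.** The diamide comes from the meso acid 1 and two equivalents of 8-aminoquinoline 2 through the diacid chloride 3. The iodides come from the phenols 5 and 9 by iodination and protection, or by protection alone.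

## Alternatives that were turned down

Alternative 1: The C8–C8' bond is cut. The secondary boronic ester A1, with boron on C8, is treated with the enantiopure lithiated ethyl benzoate A2. A boronate complex forms, the C8 group shifts onto the carbenoid carbon with loss of the benzoate, and A3 results with C8' new and boron where C7' will be attached.
- For it: every stereocentre is set by reagent control, predictably and independently, and this kind of homologation of secondary boronic esters is established chemistry. On certainty of stereocontrol it is stronger than the chosen key step.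
- Against it: the erythro relationship has to be built in two separate reagent-controlled events, each with a stoichiometric enantiopure organolithium at low temperature. Migration of a secondary alkyl group onto a secondary carbenoid is the slow case of this chemistry. A3 still lacks ring B, so a further homologation or an sp3 coupling is needed.
- Comparison: step counts are similar. The chosen route offers instead a single catalytic asymmetric event, a relative configuration that comes free from 1, and both arenes entering as simple aryl iodides.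

Alternative 2: The C7'–C8' bond is cut. The sodium enolate of the acyl oxazolidinone A4, which already holds C8 and ring A, is alkylated by the benzylic bromide A5, which holds rings B and C and the protected threo side chain. The product is the imide A6 with C8' set by the auxiliary.
- For it: auxiliary-controlled enolate benzylation is among the most dependable ways to set such a centre, and the route is convergent. On both points it is stronger than the chosen route.
- Against it: A5 is a 4-alkoxy-3,5-dimethoxybenzyl bromide that ionises readily, and it is the most valuable fragment, yet it would be used as the electrophile on a β-branched and therefore slower enolate. C8 needs its own asymmetric step beforehand. The auxiliary is stoichiometric. C9' must still be taken from the acyl level to methyl in three steps in the presence of the complete side chain.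
- Comparison: the chosen route sets C8 and C8' in one operation and carries only robust ethers through the reductions, at the price of an unproven selection.

Alternative 3: The C1–C7 bond is cut at the carbonyl level. The meso anhydride A7 is opened at one enantiotopic carbonyl by the arylzinc chloride A8 under [Rh(cod)Cl]2 and a chiral phosphoramidite, giving the keto acid A9.
- For it: it uses the same cheap meso source, and the desymmetrising acylation of arylzinc reagents by cyclic meso anhydrides is a demonstrated reaction class. On precedent of the asymmetric step it is clearly stronger than the chosen route.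
- Against it: C7 arrives as an aryl ketone next to C8. The carboxyl carbon, which becomes C7', also has to pass through an aryl ketone to receive ring B. Both core stereocentres therefore spend time α to a ketone, where the erythro arrangement can equilibrate. Two benzylic deoxygenations are then required.
- Comparison: the chosen route brings both benzylic carbons in at the methylene level, keeps C8 and C8' next to amidates that do not enolise, and treats the two ends by the same reactions. It pays with two auxiliary removals.

Key step: step 4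

## Route

Step 1
Reactants: 1 meso-2,3-dimethylsuccinic acid; 2 8-aminoquinoline (2 equiv)
Product: 4 meso-2,3-dimethyl-N1,N4-di(quinolin-8-yl)succinamide, via meso-2,3-dimethylsuccinyl dichloride 3 (not isolated)
Conditions: (COCl)2 (3 equiv), DMF (cat.), CH2Cl2, 0 °C to rt; evaporate; then added to 2 (2.2 equiv), Et3N (2.5 equiv), CH2Cl2, 0 °C to rt
Reagents that add atoms: oxalyl chloride, ClC(=O)C(=O)Cl (supplies the chlorine of intermediate 3; no atom of it remains in 4); 8-aminoquinoline, Nc1cccc2cccnc12 (the second equivalent of 2, which forms the second amide bond of 4)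
Why: Acid chloride formation followed by twofold amine acylation, each acyl chloride of 3 taking up one molecule of 2; with the dichloride added to an excess of the amine, the second acyl chloride should meet free amine, a far better nucleophile than the amide N–H of the mono-amide, before it can close to the five-membered imide. Et3N at 0 °C should not remove the α-hydrogens, so the meso configuration should be kept.

Step 2
Reactants: 5 2,6-dimethoxyphenol
Product: 6 4-iodo-2,6-dimethoxyphenol
Conditions: NIS, MeCN, 0 °C to rt, dark
Reagents that add atoms: N-iodosuccinimide, O=C1CCC(=O)N1I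
Why: Electrophilic aromatic iodination; the hydroxyl is the strongest donor and C4 is its free para position, so iodine should enter there.

Step 3
Reactants: 6 4-iodo-2,6-dimethoxyphenol
Product: 7 5-iodo-1,3-dimethoxy-2-(methoxymethoxy)benzene
Conditions: MOMCl, i-Pr2NEt, CH2Cl2, 0 °C to rt
Reagents that add atoms: chloromethyl methyl ether, COCCl
Why: O-alkylation of the phenol by the reactive α-chloro ether gives the mixed acetal, which tolerates the acetate-buffered arylations and all later basic and hydride steps.

Step 4
Reactants: 4 meso-2,3-dimethyl-N1,N4-di(quinolin-8-yl)succinamide; 7 5-iodo-1,3-dimethoxy-2-(methoxymethoxy)benzene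
Product: 8 (2R,3S)-2-[3,5-dimethoxy-4-(methoxymethoxy)benzyl]-3-methyl-N1,N4-di(quinolin-8-yl)succinamide
Conditions: Pd(OAc)2 (10 mol %), TRIP (20 mol %, the antipode that gives 8), AgOAc (1.5 equiv), 7 (1.0 equiv), PhMe/t-AmylOH, 70 °C
Reagents that add atoms: none
Why: Proposed new method: each amide of 4 binds divalent palladium through its deprotonated nitrogen and the quinoline nitrogen, phosphate-assisted C–H cleavage at the methyl group on the neighbouring carbon gives a five-membered palladacycle, oxidative addition of 7 gives tetravalent palladium, C–C reductive elimination forms the C1'–C7' bond and AgOAc takes up the iodide. The closest known reaction type is the 8-aminoquinoline-directed β-methyl C–H arylation of aliphatic amides with aryl iodides, together with its BINOL-phosphate variants that select between the two hydrogens of a methylene group; selection between two enantiotopic methyl groups of a meso diamide has not been shown. No ring is closed. C8 and C8' are not created here but become a defined pair: their erythro relationship is that of 1, and their absolute sense is set by the chiral phosphate on palladium, which meets the α-carbon as a member of the palladacycle with its large substituent on one face or the other, so that the two palladation transition states are diastereomeric. The step needs group selectivity between the two amide–methyl pairs, a stop after one arylation and no attack on the new benzylic methylene; the first rests on the opposite configuration of the two α-carbons, the other two on the limiting amount of 7, the moderate temperature and the slower cleavage of a secondary C–H bond flanked by two substituents. A second arylation should consume the minor enantiomer of 8 faster than the major one, because its remaining methyl group is the one the catalyst prefers, and this should raise the enantiomeric purity of 8. The methine C–H bonds are not cleaved and the amidate does not enolise, so the erythro relationship should survive.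

Step 5
Reactants: 9 4-iodo-2-methoxyphenol
Product: 10 1-(benzyloxy)-4-iodo-2-methoxybenzene
Conditions: BnBr, K2CO3, DMF, rt
Reagents that add atoms: benzyl bromide, BrCc1ccccc1
Why: Williamson ether synthesis on the phenoxide; the benzyl ether lasts until the final hydrogenolysis.

Step 6
Reactants: 8 (2R,3S)-2-[3,5-dimethoxy-4-(methoxymethoxy)benzyl]-3-methyl-N1,N4-di(quinolin-8-yl)succinamide; 10 1-(benzyloxy)-4-iodo-2-methoxybenzene
Product: 11 (2S,3R)-2-(4-benzyloxy-3-methoxybenzyl)-3-[3,5-dimethoxy-4-(methoxymethoxy)benzyl]-N1,N4-di(quinolin-8-yl)succinamide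
Conditions: Pd(OAc)2 (10 mol %), (BnO)2PO2H (20 mol %), AgOAc (1.5 equiv), 10 (1.5 equiv), t-AmylOH, 60 °C
Reagents that add atoms: none
Why: Known 8-aminoquinoline-directed β-methyl C–H arylation through a divalent/tetravalent palladium cycle, run without chiral ligand because the remaining methyl group C7 is the one the chiral catalyst disfavours. The only competing site is the benzylic methylene C7' next to the other amide, a secondary C–H bond between two substituents that should be cleaved more slowly at this temperature. No stereocentre is formed or touched.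

Step 7
Reactants: 11 (2S,3R)-2-(4-benzyloxy-3-methoxybenzyl)-3-[3,5-dimethoxy-4-(methoxymethoxy)benzyl]-N1,N4-di(quinolin-8-yl)succinamide
Product: 12 (2S,3R)-2-(4-benzyloxy-3-methoxybenzyl)-3-[3,5-dimethoxy-4-(methoxymethoxy)benzyl]-N1,N4-bis(tert-butoxycarbonyl)-N1,N4-di(quinolin-8-yl)succinamide
Conditions: Boc2O (4 equiv), DMAP, MeCN, 60 °C
Reagents that add atoms: di-tert-butyl dicarbonate, CC(C)(C)OC(=O)OC(=O)OC(C)(C)C
Why: DMAP-catalysed N-acylation of the secondary amides; the resulting N-acyl carbamates are twisted and electrophilic at the acyl carbon, which prepares the otherwise inert anilides for cleavage.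

Step 8
Reactants: 12 (2S,3R)-2-(4-benzyloxy-3-methoxybenzyl)-3-[3,5-dimethoxy-4-(methoxymethoxy)benzyl]-N1,N4-bis(tert-butoxycarbonyl)-N1,N4-di(quinolin-8-yl)succinamide
Product: 13 (2S,3R)-2-(4-benzyloxy-3-methoxybenzyl)-3-[3,5-dimethoxy-4-(methoxymethoxy)benzyl]butane-1,4-diol
Conditions: LiBH4 (excess), THF/MeOH, 0 °C to rt
Reagents that add atoms: none
Why: Reductive cleavage of N-acyl carbamates: hydride adds to the acyl carbonyl, the carbamate anion leaves and the aldehyde is reduced at once, faster than it can enolise, so C8 and C8' should be untouched. Lactone formation after the first reduction would still end in 13.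

Step 9
Reactants: 13 (2S,3R)-2-(4-benzyloxy-3-methoxybenzyl)-3-[3,5-dimethoxy-4-(methoxymethoxy)benzyl]butane-1,4-diol
Product: 14 (2S,3R)-2-(4-benzyloxy-3-methoxybenzyl)-3-[3,5-dimethoxy-4-(methoxymethoxy)benzyl]butane-1,4-diyl dimethanesulfonate
Conditions: MsCl (3 equiv), Et3N (4 equiv), CH2Cl2, −20 to 0 °C
Reagents that add atoms: methanesulfonyl chloride, CS(=O)(=O)Cl
Why: Sulfonylation through the sulfene is fast at both hydroxyls at low temperature, so the mono-sulfonate should not have time to cyclise by intramolecular displacement to a tetrahydrofuran, which is the known side path of 1,4-diols under slower sulfonylation.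

Step 10
Reactants: 14 (2S,3R)-2-(4-benzyloxy-3-methoxybenzyl)-3-[3,5-dimethoxy-4-(methoxymethoxy)benzyl]butane-1,4-diyl dimethanesulfonate
Product: 15 (2S,3R)-1-(4-benzyloxy-3-methoxyphenyl)-4-[3,5-dimethoxy-4-(methoxymethoxy)phenyl]-2,3-dimethylbutane
Conditions: LiEt3BH (6 equiv), THF, 0 to 50 °C
Reagents that add atoms: none
Why: SN2 displacement of the two primary sulfonates by hydride turns C9 and C9' into methyl groups; the stereocentres are β to the reacting carbons and are not involved.

Step 11
Reactants: 15 (2S,3R)-1-(4-benzyloxy-3-methoxyphenyl)-4-[3,5-dimethoxy-4-(methoxymethoxy)phenyl]-2,3-dimethylbutane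
Product: 16 4-[(2R,3S)-4-(4-benzyloxy-3-methoxyphenyl)-2,3-dimethylbutyl]-2,6-dimethoxyphenol
Conditions: conc. HCl (cat.), MeOH, 50 °C
Reagents that add atoms: none
Why: Acid-catalysed acetal exchange with methanol releases the ring B phenol; the benzyl ether of ring A is stable to these conditions.

Step 12
Reactants: 16 4-[(2R,3S)-4-(4-benzyloxy-3-methoxyphenyl)-2,3-dimethylbutyl]-2,6-dimethoxyphenol; 17 methyl (R)-lactate
Product: 18 methyl (S)-2-{4-[(2R,3S)-4-(4-benzyloxy-3-methoxyphenyl)-2,3-dimethylbutyl]-2,6-dimethoxyphenoxy}propanoate
Conditions: PPh3, DIAD, THF, 0 °C to rt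
Reagents that add atoms: none
Why: Mitsunobu reaction; the phenoxide displaces the activated lactate oxygen by SN2 with inversion, which turns the (R) alcohol into the (S) aryl ether and so sets C8''.

Step 13
Reactants: 18 methyl (S)-2-{4-[(2R,3S)-4-(4-benzyloxy-3-methoxyphenyl)-2,3-dimethylbutyl]-2,6-dimethoxyphenoxy}propanoate
Product: 19 (S)-2-{4-[(2R,3S)-4-(4-benzyloxy-3-methoxyphenyl)-2,3-dimethylbutyl]-2,6-dimethoxyphenoxy}-N-methoxy-N-methylpropanamide
Conditions: MeNH(OMe)·HCl, i-PrMgCl, THF, −20 to 0 °C
Reagents that add atoms: N,O-dimethylhydroxylamine hydrochloride, CNOC.Cl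
Why: Aminolysis of the ester by the chloromagnesium amide gives the Weinreb amide at low temperature, where the weakly basic amide should not deprotonate C8''.

Step 14
Reactants: 19 (S)-2-{4-[(2R,3S)-4-(4-benzyloxy-3-methoxyphenyl)-2,3-dimethylbutyl]-2,6-dimethoxyphenoxy}-N-methoxy-N-methylpropanamide; 10 1-(benzyloxy)-4-iodo-2-methoxybenzene
Product: 21 (S)-1-(4-benzyloxy-3-methoxyphenyl)-2-{4-[(2R,3S)-4-(4-benzyloxy-3-methoxyphenyl)-2,3-dimethylbutyl]-2,6-dimethoxyphenoxy}propan-1-one, via (4-benzyloxy-3-methoxyphenyl)magnesium chloride 20 (not isolated)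
Conditions: 10, i-PrMgCl·LiCl, THF, 0 °C to rt; then 19, THF, 0 °C to rt; aq. NH4Cl
Reagents that add atoms: isopropylmagnesium chloride–lithium chloride, CC(C)[Mg]Cl.[Li+].[Cl-] (supplies Mg and Cl of intermediate 20; no atom of it remains in 21)
Why: Iodine–magnesium exchange followed by the Weinreb ketone synthesis forms the C1''–C7'' bond; the chelated tetrahedral intermediate blocks a second addition and keeps C8'' from enolising until the neutral work-up.

Step 15
Reactants: 21 (S)-1-(4-benzyloxy-3-methoxyphenyl)-2-{4-[(2R,3S)-4-(4-benzyloxy-3-methoxyphenyl)-2,3-dimethylbutyl]-2,6-dimethoxyphenoxy}propan-1-one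
Product: 22 (1S,2S)-1-(4-benzyloxy-3-methoxyphenyl)-2-{4-[(2R,3S)-4-(4-benzyloxy-3-methoxyphenyl)-2,3-dimethylbutyl]-2,6-dimethoxyphenoxy}propan-1-ol
Conditions: KBH(s-Bu)3, THF, −78 °C
Reagents that add atoms: none
Why: Felkin–Anh reduction by a bulky hydride with a weakly chelating counter-ion: the hydride comes in anti to the C8''–O bond and past the hydrogen on C8'', which should give the (7''S) alcohol, threo to the (8''S) centre. Chelation control would give the erythro isomer and is suppressed by the potassium counter-ion and the hindered borohydride.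

Step 16
Reactants: 22 (1S,2S)-1-(4-benzyloxy-3-methoxyphenyl)-2-{4-[(2R,3S)-4-(4-benzyloxy-3-methoxyphenyl)-2,3-dimethylbutyl]-2,6-dimethoxyphenoxy}propan-1-ol
Product: 23 (+)-(7''S,8S,8'R,8''S)-4,4''-dihydroxy-3,3',3'',5'-tetramethoxy-4',8''-oxy-8,8'-sesquineolignan-7''-ol
Conditions: H2 (1 atm), 10% Pd/C, EtOAc, rt
Reagents that add atoms: none
Why: Hydrogenolysis of the two benzyl aryl ethers; in a neutral, non-acidic solvent the unactivated secondary benzylic alcohol should be cleaved much more slowly than the O-benzyl groups, and no stereocentre is affected.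

## Compound list

1 | meso-2,3-dimethylsuccinic acid | C[C@@H](C(=O)O)[C@H](C)C(=O)O | starting material
2 | 8-aminoquinoline | Nc1cccc2cccnc12 | starting material
3 | meso-2,3-dimethylsuccinyl dichloride | C[C@@H](C(=O)Cl)[C@H](C)C(=O)Cl | intermediate (not isolated)
4 | meso-2,3-dimethyl-N1,N4-di(quinolin-8-yl)succinamide | C[C@H](C(=O)Nc1cccc2cccnc12)[C@H](C(=O)Nc1cccc2cccnc12)C | intermediate
5 | 2,6-dimethoxyphenol | COc1cccc(OC)c1O | starting material
6 | 4-iodo-2,6-dimethoxyphenol | COc1cc(I)cc(OC)c1O | intermediate
7 | 5-iodo-1,3-dimethoxy-2-(methoxymethoxy)benzene | COCOc1c(OC)cc(I)cc1OC | intermediate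
8 | (2R,3S)-2-[3,5-dimethoxy-4-(methoxymethoxy)benzyl]-3-methyl-N1,N4-di(quinolin-8-yl)succinamide | C[C@H](C(=O)Nc1cccc2cccnc12)[C@H](C(=O)Nc1cccc2cccnc12)Cc1cc(OC)c(OCOC)c(OC)c1 | intermediate
9 | 4-iodo-2-methoxyphenol | COc1cc(I)ccc1O | starting material
10 | 1-(benzyloxy)-4-iodo-2-methoxybenzene | COc1cc(I)ccc1OCc1ccccc1 | intermediate
11 | (2S,3R)-2-(4-benzyloxy-3-methoxybenzyl)-3-[3,5-dimethoxy-4-(methoxymethoxy)benzyl]-N1,N4-di(quinolin-8-yl)succinamide | COc1cc(C[C@H](C(=O)Nc2cccc3cccnc23)[C@H](C(=O)Nc2cccc3cccnc23)Cc2cc(OC)c(OCOC)c(OC)c2)ccc1OCc1ccccc1 | intermediate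
12 | (2S,3R)-2-(4-benzyloxy-3-methoxybenzyl)-3-[3,5-dimethoxy-4-(methoxymethoxy)benzyl]-N1,N4-bis(tert-butoxycarbonyl)-N1,N4-di(quinolin-8-yl)succinamide (the bis-N-Boc derivative of 11) | COc1cc(C[C@H](C(=O)N(C(=O)OC(C)(C)C)c2cccc3cccnc23)[C@H](C(=O)N(C(=O)OC(C)(C)C)c2cccc3cccnc23)Cc2cc(OC)c(OCOC)c(OC)c2)ccc1OCc1ccccc1 | intermediate
13 | (2S,3R)-2-(4-benzyloxy-3-methoxybenzyl)-3-[3,5-dimethoxy-4-(methoxymethoxy)benzyl]butane-1,4-diol | COc1cc(C[C@H](CO)[C@H](CO)Cc2cc(OC)c(OCOC)c(OC)c2)ccc1OCc1ccccc1 | intermediate
14 | (2S,3R)-2-(4-benzyloxy-3-methoxybenzyl)-3-[3,5-dimethoxy-4-(methoxymethoxy)benzyl]butane-1,4-diyl dimethanesulfonate | COc1cc(C[C@H](COS(C)(=O)=O)[C@H](COS(C)(=O)=O)Cc2cc(OC)c(OCOC)c(OC)c2)ccc1OCc1ccccc1 | intermediate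
15 | (2S,3R)-1-(4-benzyloxy-3-methoxyphenyl)-4-[3,5-dimethoxy-4-(methoxymethoxy)phenyl]-2,3-dimethylbutane | COc1cc(C[C@H](C)[C@H](C)Cc2cc(OC)c(OCOC)c(OC)c2)ccc1OCc1ccccc1 | intermediate
16 | 4-[(2R,3S)-4-(4-benzyloxy-3-methoxyphenyl)-2,3-dimethylbutyl]-2,6-dimethoxyphenol | COc1cc(C[C@H](C)[C@H](C)Cc2cc(OC)c(O)c(OC)c2)ccc1OCc1ccccc1 | intermediate
17 | methyl (R)-lactate | C[C@@H](O)C(=O)OC | starting material
18 | methyl (S)-2-{4-[(2R,3S)-4-(4-benzyloxy-3-methoxyphenyl)-2,3-dimethylbutyl]-2,6-dimethoxyphenoxy}propanoate | COc1cc(C[C@H](C)[C@H](C)Cc2cc(OC)c(O[C@@H](C)C(=O)OC)c(OC)c2)ccc1OCc1ccccc1 | intermediate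
19 | (S)-2-{4-[(2R,3S)-4-(4-benzyloxy-3-methoxyphenyl)-2,3-dimethylbutyl]-2,6-dimethoxyphenoxy}-N-methoxy-N-methylpropanamide | COc1cc(C[C@H](C)[C@H](C)Cc2cc(OC)c(O[C@@H](C)C(=O)N(C)OC)c(OC)c2)ccc1OCc1ccccc1 | intermediate
20 | (4-benzyloxy-3-methoxyphenyl)magnesium chloride (as its LiCl complex) | COc1cc([Mg]Cl)ccc1OCc1ccccc1 | intermediate (not isolated)
21 | (S)-1-(4-benzyloxy-3-methoxyphenyl)-2-{4-[(2R,3S)-4-(4-benzyloxy-3-methoxyphenyl)-2,3-dimethylbutyl]-2,6-dimethoxyphenoxy}propan-1-one | COc1cc(C[C@H](C)[C@H](C)Cc2cc(OC)c(O[C@@H](C)C(=O)c3ccc(OCc4ccccc4)c(OC)c3)c(OC)c2)ccc1OCc1ccccc1 | intermediate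
22 | (1S,2S)-1-(4-benzyloxy-3-methoxyphenyl)-2-{4-[(2R,3S)-4-(4-benzyloxy-3-methoxyphenyl)-2,3-dimethylbutyl]-2,6-dimethoxyphenoxy}propan-1-ol | COc1cc(C[C@H](C)[C@H](C)Cc2cc(OC)c(O[C@@H](C)[C@@H](O)c3ccc(OCc4ccccc4)c(OC)c3)c(OC)c2)ccc1OCc1ccccc1 | intermediate
23 | (+)-(7''S,8S,8'R,8''S)-4,4''-dihydroxy-3,3',3'',5'-tetramethoxy-4',8''-oxy-8,8'-sesquineolignan-7''-ol | COc1cc(C[C@H](C)[C@H](C)Cc2cc(OC)c(O[C@@H](C)[C@@H](O)c3ccc(O)c(OC)c3)c(OC)c2)ccc1O | target

## Step count and least certain steps

Total step count: 16. Longest linear sequence: 14 steps (5 → 6 → 7 → 8 → 11 → 12 → 13 → 14 → 15 → 16 → 18 → 19 → 21 → 22 → 23; steps 2, 3, 4 and 6 to 16).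

**Step 4 (key step).** The most likely failure is poor discrimination between the two enantiotopic amide–methyl pairs. C–H cleavage assisted by acetate, without the chiral phosphate, would give racemic product. If palladation is reversible, the selection moves to a later step that the ligand may not control. The two 8-aminoquinoline amides may also bind one palladium together and remove it from the cycle, and arylation may fail to stop at one methyl group.

The fallback uses known chemistry, sets out from 1 and comes back at 8. Acid 1 is closed with acetyl chloride to meso-2,3-dimethylsuccinic anhydride F1 (the compound A7 above). Cinchona-alkaloid-mediated methanolysis (MeOH, toluene, −55 °C) opens one enantiotopic carbonyl to (2R,3S)-4-methoxy-2,3-dimethyl-4-oxobutanoic acid F2; quinine and quinidine give opposite hemiesters, and the one that delivers F2 is used. The free acid is coupled with 2 to methyl (2S,3R)-2,3-dimethyl-4-oxo-4-(quinolin-8-ylamino)butanoate F3. Ordinary directed arylation with 7 (Pd(OAc)2, AgOAc) gives methyl (2S,3R)-3-[3,5-dimethoxy-4-(methoxymethoxy)benzyl]-2-methyl-4-oxo-4-(quinolin-8-ylamino)butanoate F4, because only one directing group is present and only one methyl group lies within its reach. LiOH hydrolysis at 0 °C gives (2S,3R)-3-[3,5-dimethoxy-4-(methoxymethoxy)benzyl]-2-methyl-4-oxo-4-(quinolin-8-ylamino)butanoic acid F5, and a second coupling with 2 gives 8.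

**Step 6.** The likely failure is competing arylation at the benzylic methylene C7' through the neighbouring amide on C9'. Both amides can direct palladium, and 8-aminoquinoline amides are known to arylate methylene groups at higher temperature.

The fallback keeps only one directing group in the molecule at a time. It sets out from 1, follows the fallback of step 4 as far as F4, and comes back at 13. F4 is acyl-activated with Boc2O/DMAP to methyl (2S,3R)-4-[(tert-butoxycarbonyl)(quinolin-8-yl)amino]-3-[3,5-dimethoxy-4-(methoxymethoxy)benzyl]-2-methyl-4-oxobutanoate F6. NaBH4 in EtOH at 0 °C reduces the activated carbonyl, and the alcohol closes onto the methyl ester to give (3S,4R)-4-[3,5-dimethoxy-4-(methoxymethoxy)benzyl]-3-methyldihydrofuran-2(3H)-one F7. The AlMe3-activated amine 2 opens the lactone to (2S,3R)-3-[3,5-dimethoxy-4-(methoxymethoxy)benzyl]-4-hydroxy-2-methyl-N-(quinolin-8-yl)butanamide F8, with the auxiliary now on C9. Acetylation (Ac2O, pyridine) gives (2R,3S)-2-[3,5-dimethoxy-4-(methoxymethoxy)benzyl]-3-methyl-4-oxo-4-(quinolin-8-ylamino)butyl acetate F9. Directed arylation of the methyl group with 10 gives (2R,3S)-3-(4-benzyloxy-3-methoxybenzyl)-2-[3,5-dimethoxy-4-(methoxymethoxy)benzyl]-4-oxo-4-(quinolin-8-ylamino)butyl acetate F10; the benzylic methylene is now γ to the only amide and out of reach. Boc2O/DMAP gives (2R,3S)-3-(4-benzyloxy-3-methoxybenzyl)-4-[(tert-butoxycarbonyl)(quinolin-8-yl)amino]-2-[3,5-dimethoxy-4-(methoxymethoxy)benzyl]-4-oxobutyl acetate F11, and LiBH4 cleaves the activated amide and the acetate together to give 13.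

**Step 7 (with step 8).** The likely failure is incomplete N-acylation of two hindered, α-branched, neighbouring amides. In step 8, hydride may also attack the carbamate carbonyl, which returns the amide.

The fallback sets out from 11 and comes back at 13. Hydrozirconation of both amides with Cp2Zr(H)Cl in THF gives, after hydrolysis of the zirconated hemiaminals, (2S,3R)-2-(4-benzyloxy-3-methoxybenzyl)-3-[3,5-dimethoxy-4-(methoxymethoxy)benzyl]butanedial F12. It is reduced in the same flask with NaBH4 to 13 before the α-centres can equilibrate.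

**Step 1.** The likely failure is ring closure. The mono-activated acid may close to the anhydride during chlorination, or the mono-amide may close to the N-quinolinyl succinimide before the second molecule of 2 arrives. Either stops the sequence at one amide bond. Epimerisation of an activated acyl centre would give the racemic diastereomer.

The fallback sets out from 1 and comes back at 4. Fischer esterification (MeOH, H2SO4) gives dimethyl meso-2,3-dimethylsuccinate F13. Its two ester groups are then aminolysed by the dimethylaluminium amide made from 2 (2.2 equiv) and AlMe3 in toluene at 80 °C. No acyl donor reactive enough to cyclise is present.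

**Step 15.** The likely failure is poor facial selectivity. The counter-ion may chelate the carbonyl oxygen with the aryloxy or methoxy oxygens of ring B, which would favour the erythro alcohol.

The fallback moves the creation of C7'' into the C–C bond formation. It sets out from 18 and comes back at 22. Reduction with i-Bu2AlH in CH2Cl2 at −78 °C gives (S)-2-{4-[(2R,3S)-4-(4-benzyloxy-3-methoxyphenyl)-2,3-dimethylbutyl]-2,6-dimethoxyphenoxy}propanal F14. The aryl Grignard reagent 20 is added to it at −78 °C in the presence of MgBr2·OEt2. Under chelation control the aryl group enters past the hydrogen on C8'', which leads to the threo alcohol 22.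

## Further compounds

F1 | step 4 | meso-2,3-dimethylsuccinic anhydride [(3R,4S)-3,4-dimethyldihydrofuran-2,5-dione] | C[C@H]1C(=O)OC(=O)[C@H]1C
F2 | step 4 | (2R,3S)-4-methoxy-2,3-dimethyl-4-oxobutanoic acid | C[C@H](C(=O)OC)[C@H](C(=O)O)C
F3 | step 4 | methyl (2S,3R)-2,3-dimethyl-4-oxo-4-(quinolin-8-ylamino)butanoate | C[C@H](C(=O)OC)[C@H](C(=O)Nc1cccc2cccnc12)C
F4 | step 4 | methyl (2S,3R)-3-[3,5-dimethoxy-4-(methoxymethoxy)benzyl]-2-methyl-4-oxo-4-(quinolin-8-ylamino)butanoate | C[C@H](C(=O)OC)[C@H](C(=O)Nc1cccc2cccnc12)Cc1cc(OC)c(OCOC)c(OC)c1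
F5 | step 4 | (2S,3R)-3-[3,5-dimethoxy-4-(methoxymethoxy)benzyl]-2-methyl-4-oxo-4-(quinolin-8-ylamino)butanoic acid | C[C@H](C(=O)O)[C@H](C(=O)Nc1cccc2cccnc12)Cc1cc(OC)c(OCOC)c(OC)c1
F6 | step 6 | methyl (2S,3R)-4-[(tert-butoxycarbonyl)(quinolin-8-yl)amino]-3-[3,5-dimethoxy-4-(methoxymethoxy)benzyl]-2-methyl-4-oxobutanoate | C[C@H](C(=O)OC)[C@H](C(=O)N(C(=O)OC(C)(C)C)c1cccc2cccnc12)Cc1cc(OC)c(OCOC)c(OC)c1
F7 | step 6 | (3S,4R)-4-[3,5-dimethoxy-4-(methoxymethoxy)benzyl]-3-methyldihydrofuran-2(3H)-one | C[C@@H]1C(=O)OC[C@@H]1Cc1cc(OC)c(OCOC)c(OC)c1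
F8 | step 6 | (2S,3R)-3-[3,5-dimethoxy-4-(methoxymethoxy)benzyl]-4-hydroxy-2-methyl-N-(quinolin-8-yl)butanamide | C[C@H](C(=O)Nc1cccc2cccnc12)[C@H](CO)Cc1cc(OC)c(OCOC)c(OC)c1
F9 | step 6 | (2R,3S)-2-[3,5-dimethoxy-4-(methoxymethoxy)benzyl]-3-methyl-4-oxo-4-(quinolin-8-ylamino)butyl acetate | C[C@H](C(=O)Nc1cccc2cccnc12)[C@H](COC(C)=O)Cc1cc(OC)c(OCOC)c(OC)c1
F10 | step 6 | (2R,3S)-3-(4-benzyloxy-3-methoxybenzyl)-2-[3,5-dimethoxy-4-(methoxymethoxy)benzyl]-4-oxo-4-(quinolin-8-ylamino)butyl acetate | COc1cc(C[C@H](C(=O)Nc2cccc3cccnc23)[C@H](COC(C)=O)Cc2cc(OC)c(OCOC)c(OC)c2)ccc1OCc1ccccc1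
F11 | step 6 | (2R,3S)-3-(4-benzyloxy-3-methoxybenzyl)-4-[(tert-butoxycarbonyl)(quinolin-8-yl)amino]-2-[3,5-dimethoxy-4-(methoxymethoxy)benzyl]-4-oxobutyl acetate | COc1cc(C[C@H](C(=O)N(C(=O)OC(C)(C)C)c2cccc3cccnc23)[C@H](COC(C)=O)Cc2cc(OC)c(OCOC)c(OC)c2)ccc1OCc1ccccc1
F12 | step 7 | (2S,3R)-2-(4-benzyloxy-3-methoxybenzyl)-3-[3,5-dimethoxy-4-(methoxymethoxy)benzyl]butanedial | COc1cc(C[C@H](C=O)[C@H](C=O)Cc2cc(OC)c(OCOC)c(OC)c2)ccc1OCc1ccccc1
F13 | step 1 | dimethyl meso-2,3-dimethylsuccinate | C[C@@H](C(=O)OC)[C@H](C)C(=O)OC
F14 | step 15 | (S)-2-{4-[(2R,3S)-4-(4-benzyloxy-3-methoxyphenyl)-2,3-dimethylbutyl]-2,6-dimethoxyphenoxy}propanal | COc1cc(C[C@H](C)[C@H](C)Cc2cc(OC)c(O[C@@H](C)C=O)c(OC)c2)ccc1OCc1ccccc1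
A1 | alternative 1 | (S)-2-[1-(4-benzyloxy-3-methoxyphenyl)propan-2-yl]-4,4,5,5-tetramethyl-1,3,2-dioxaborolane | COc1cc(C[C@H](C)B2OC(C)(C)C(C)(C)O2)ccc1OCc1ccccc1
A2 | alternative 1 | (R)-1-lithioethyl 2,4,6-triisopropylbenzoate | [Li][C@H](C)OC(=O)c1c(C(C)C)cc(C(C)C)cc1C(C)C
A3 | alternative 1 | 2-[(2S,3S)-4-(4-benzyloxy-3-methoxyphenyl)-3-methylbutan-2-yl]-4,4,5,5-tetramethyl-1,3,2-dioxaborolane | COc1cc(C[C@H](C)[C@H](C)B2OC(C)(C)C(C)(C)O2)ccc1OCc1ccccc1
A4 | alternative 2 | (R)-4-benzyl-3-[(3S)-4-(4-benzyloxy-3-methoxyphenyl)-3-methylbutanoyl]oxazolidin-2-one | COc1cc(C[C@H](C)CC(=O)N2C(=O)OC[C@H]2Cc2ccccc2)ccc1OCc1ccccc1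
A5 | alternative 2 | 5-(bromomethyl)-2-{[(1S,2S)-1-(4-benzyloxy-3-methoxyphenyl)-1-[(benzyloxy)methoxy]propan-2-yl]oxy}-1,3-dimethoxybenzene | BrCc1cc(OC)c(O[C@@H](C)[C@@H](OCOCc2ccccc2)c2ccc(OCc3ccccc3)c(OC)c2)c(OC)c1
A6 | alternative 2 | alkylated imide carrying rings A, B and C, with C9' as the acyl carbon on (R)-4-benzyloxazolidin-2-one and (2R,3S) configuration in the butanoyl chain | COc1cc(C[C@H](C)[C@H](C(=O)N2C(=O)OC[C@H]2Cc2ccccc2)Cc2cc(OC)c(O[C@@H](C)[C@@H](OCOCc3ccccc3)c3ccc(OCc4ccccc4)c(OC)c3)c(OC)c2)ccc1OCc1ccccc1
A7 | alternative 3 | meso-2,3-dimethylsuccinic anhydride | C[C@H]1C(=O)OC(=O)[C@H]1C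
A8 | alternative 3 | (4-benzyloxy-3-methoxyphenyl)zinc chloride | COc1cc([Zn]Cl)ccc1OCc1ccccc1
A9 | alternative 3 | (2S,3R)-4-(4-benzyloxy-3-methoxyphenyl)-2,3-dimethyl-4-oxobutanoic acid | COc1cc(C(=O)[C@H](C)[C@H](C)C(=O)O)ccc1OCc1ccccc1
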